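The plan disconnects only the two aryl–methyl bonds at C6 and C8 of ring A; C2 (S), ring C and the oxygen pattern of ring B are bought with (S)-hesperetin. The key step exploits the fact that, in a 5-hydroxy-7-methoxy ring A, C6 and C8 are the only unsubstituted carbons and the most electron-rich ones: both are brominated, then both C–Br bonds are exchanged for C–CH3 in one twofold palladium-catalysed Stille coupling with SnMe4. Its precursor is the 6,8-dibromoflavanone carrying free chelated O5–H, O7–CH3 and the ring B O3' phenol as acetate; that phenol, para-unsubstituted and flanked by O4'–CH3, is finally oxidised to the methoxy-para-quinone.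

Key step: step 4

Remark: (S)-hesperetin is taken as the enantiomerically pure (2S) aglycone; ordinary commercial hesperetin can be partly racemic and would not serve.
Remark: in the two twofold steps the order in which C6 and C8 react has no bearing on the outcome; the transient compounds 7 and 10 are drawn with C6 brominated first and C8 methylated first.

Step 1
Reactants: 1 (S)-hesperetin; 2 trimethylsilyldiazomethane
Product: 3 (2S)-5-hydroxy-2-(3-hydroxy-4-methoxyphenyl)-7-methoxychroman-4-one ((S)-7-O-methylhesperetin)
Conditions: Me3SiCHN2 (1.1 equiv, 2 M in hexanes, dropwise), MeOH/toluene 1:3, 0 °C to rt; AcOH quench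
Reagents that add atoms: trimethylsilyldiazomethane, C[Si](C)(C)C=[N+]=[N-]
Why: O-methylation of a phenol by a diazoalkane (methanol releases diazomethane from the silyl reagent in the flask) follows acidity, so O7–H of ring A, a vinylogous carboxylic acid para to the C4 carbonyl, should react well before the ordinary O3'–H of ring B and the O5–H held in a hydrogen bond to C4=O, while the neutral medium cannot open ring C or epimerise C2.

Step 2
Reactants: 3 (S)-7-O-methylhesperetin; 4 acetic anhydride
Product: 5 (2S)-2-(3-acetoxy-4-methoxyphenyl)-5-hydroxy-7-methoxychroman-4-one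
Conditions: Ac2O (1.2 equiv), pyridine (3 equiv), CH2Cl2, 0 °C to rt
Reagents that add atoms: acetic anhydride, CC(=O)OC(C)=O
Why: O-acylation with a slight excess of anhydride and a weak base should esterify only the free ring B phenol O3'–H, because O5–H is tied up in its hydrogen bond to the C4 carbonyl and is not acetylated without a nucleophilic catalyst.

Step 3
Reactants: 5 (2S)-2-(3-acetoxy-4-methoxyphenyl)-5-hydroxy-7-methoxychroman-4-one; 6 N-bromosuccinimide
Product: 8 (2S)-2-(3-acetoxy-4-methoxyphenyl)-6,8-dibromo-5-hydroxy-7-methoxychroman-4-one, via 6-bromo monobromide 7 (not isolated)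
Conditions: NBS (2.1 equiv), DMF, 0 °C to rt, dark
Reagents that add atoms: N-bromosuccinimide, O=C1CCC(=O)N1Br
Why: Electrophilic aromatic bromination: C6 and C8 are ortho or para to O5–H, O7–CH3 and O1 and are the only unsubstituted carbons of ring A, whereas ring B is deactivated by its acetate, so two equivalents of the N-bromoimide should stop cleanly at the 6,8-dibromide without touching C3 or C2.

Step 4
Reactants: 8 (2S)-2-(3-acetoxy-4-methoxyphenyl)-6,8-dibromo-5-hydroxy-7-methoxychroman-4-one; 9 tetramethyltin
Product: 11 (2S)-2-(3-acetoxy-4-methoxyphenyl)-5-hydroxy-7-methoxy-6,8-dimethylchroman-4-one, via 6-bromo-8-methyl monocoupled bromide 10 (not isolated)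
Conditions: SnMe4 (4 equiv), Pd(P(t-Bu)3)2 (10 mol %), CsF (5 equiv, dried), 1,4-dioxane, sealed tube, 80 °C
Reagents that add atoms: tetramethyltin, C[Sn](C)(C)C
Why: Zerovalent palladium carrying a single bulky, electron-rich P(t-Bu)3 ligand inserts into the hindered C8–Br and C6–Br bonds in turn, fluoride turns SnMe4 into a pentacoordinate fluorostannate that passes one methyl group to each arylpalladium bromide, and reductive elimination forms the C8–CH3 and C6–CH3 bonds and returns the catalyst. The closest known reaction type is the fluoride-promoted Stille methylation of ortho,ortho'-disubstituted electron-rich aryl bromides, used here twice on one ring. No ring is closed and no stereocentre is made; C2 keeps the (S) configuration brought in with 1 because no bond at C2 or C3 is touched. The step needs complete twofold coupling without protodebromination, without enolisation at C3 (which would expel O1, open ring C to the chalcone and racemise C2) and without attack on ring B. These are secured by the absence of β-hydrogen in the methyl group, by the fact that ring A holds the only two carbon–halogen bonds, and by the acidic O5–H, which takes up fluoride as the chelated cesium phenoxide so that C4=O becomes part of a vinylogous carboxylate and C3–H is hardly acidic in the sparingly soluble CsF–dioxane medium. Any acetate lost to fluoride is of no consequence, since step 5 removes that group in any case.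

Step 5
Reactants: 11 (2S)-2-(3-acetoxy-4-methoxyphenyl)-5-hydroxy-7-methoxy-6,8-dimethylchroman-4-one
Product: 12 (2S)-5-hydroxy-2-(3-hydroxy-4-methoxyphenyl)-7-methoxy-6,8-dimethylchroman-4-one
Conditions: HCl (1.25 M in MeOH), MeOH/CH2Cl2 1:1, rt to 40 °C
Reagents that add atoms: none
Why: Acid-catalysed transesterification (methanolysis) of the aryl acetate frees the ring B phenol under conditions in which C3 is not deprotonated, so ring C stays closed and C2 keeps its (S) configuration.

Step 6
Reactants: 12 (2S)-5-hydroxy-2-(3-hydroxy-4-methoxyphenyl)-7-methoxy-6,8-dimethylchroman-4-one; 13 potassium nitrosodisulfonate K2NO(SO3)2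
Product: 14 2-[(2S)-5-hydroxy-7-methoxy-6,8-dimethyl-4-oxochroman-2-yl]-5-methoxycyclohexa-2,5-diene-1,4-dione (target)
Conditions: K2NO(SO3)2 (2.5 equiv), aq KH2PO4 (pH 6), acetone/H2O, 0 °C to rt
Reagents that add atoms: potassium nitrosodisulfonate K2NO(SO3)2, [K+].[K+].[O]N(S(=O)(=O)[O-])S(=O)(=O)[O-]
Why: Teuber oxidation: the nitroxyl radical removes the hydrogen of O3'–H, a second equivalent adds at the unsubstituted para carbon C6' and imidodisulfonate is lost to give the 1,4-quinone with O4'–CH3 retained, the hydrogen-bonded O5–H on the fully substituted, acyl-bearing ring A being much harder to oxidise in the buffered, nearly neutral medium.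

Compound list
1 | (S)-hesperetin, (2S)-5,7-dihydroxy-2-(3-hydroxy-4-methoxyphenyl)chroman-4-one | COc1ccc(cc1O)[C@@H]2CC(=O)c3c(O)cc(O)cc3O2 | starting material
2 | trimethylsilyldiazomethane | C[Si](C)(C)C=[N+]=[N-] | starting material
3 | (2S)-5-hydroxy-2-(3-hydroxy-4-methoxyphenyl)-7-methoxychroman-4-one | COc1ccc(cc1O)[C@@H]2CC(=O)c3c(O)cc(OC)cc3O2 | intermediate
4 | acetic anhydride | CC(=O)OC(C)=O | starting material
5 | (2S)-2-(3-acetoxy-4-methoxyphenyl)-5-hydroxy-7-methoxychroman-4-one | COc1ccc(cc1OC(C)=O)[C@@H]2CC(=O)c3c(O)cc(OC)cc3O2 | intermediate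
6 | N-bromosuccinimide | O=C1CCC(=O)N1Br | starting material
7 | (2S)-2-(3-acetoxy-4-methoxyphenyl)-6-bromo-5-hydroxy-7-methoxychroman-4-one (not isolated) | COc1ccc(cc1OC(C)=O)[C@@H]2CC(=O)c3c(O)c(Br)c(OC)cc3O2 | intermediate
8 | (2S)-2-(3-acetoxy-4-methoxyphenyl)-6,8-dibromo-5-hydroxy-7-methoxychroman-4-one | COc1ccc(cc1OC(C)=O)[C@@H]2CC(=O)c3c(O)c(Br)c(OC)c(Br)c3O2 | intermediate
9 | tetramethyltin | C[Sn](C)(C)C | starting material
10 | (2S)-2-(3-acetoxy-4-methoxyphenyl)-6-bromo-5-hydroxy-7-methoxy-8-methylchroman-4-one (not isolated) | COc1ccc(cc1OC(C)=O)[C@@H]2CC(=O)c3c(O)c(Br)c(OC)c(C)c3O2 | intermediate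
11 | (2S)-2-(3-acetoxy-4-methoxyphenyl)-5-hydroxy-7-methoxy-6,8-dimethylchroman-4-one | COc1ccc(cc1OC(C)=O)[C@@H]2CC(=O)c3c(O)c(C)c(OC)c(C)c3O2 | intermediate
12 | (2S)-5-hydroxy-2-(3-hydroxy-4-methoxyphenyl)-7-methoxy-6,8-dimethylchroman-4-one | COc1ccc(cc1O)[C@@H]2CC(=O)c3c(O)c(C)c(OC)c(C)c3O2 | intermediate
13 | potassium nitrosodisulfonate K2NO(SO3)2 | [K+].[K+].[O]N(S(=O)(=O)[O-])S(=O)(=O)[O-] | starting material
14 | 2-[(2S)-5-hydroxy-7-methoxy-6,8-dimethyl-4-oxochroman-2-yl]-5-methoxycyclohexa-2,5-diene-1,4-dione | COC1=CC(=O)C([C@@H]2CC(=O)c3c(O)c(C)c(OC)c(C)c3O2)=CC1=O | target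

Total step count: 6. Longest linear sequence: 6 steps (1 → 3 → 5 → 8 → 11 → 12 → 14).

Steps most likely to fail

Step 4 (twofold Stille methylation). What may go wrong is erosion of the C2 configuration through fluoride-induced opening of ring C, or stalling after the first coupling with protodebromination of the remaining C–Br bond. The fallback gives up tin and fluoride for a base-free Negishi methylation of a more reactive dihalide. It sets out from 5, which N-iodosuccinimide (2.1 equiv, DMF, rt) should iodinate at C6 and C8 to give (2S)-2-(3-acetoxy-4-methoxyphenyl)-5-hydroxy-6,8-diiodo-7-methoxychroman-4-one F1. The two C–I bonds undergo oxidative addition to zerovalent palladium at room temperature, so MeZnCl (5 equiv, one consumed by O5–H) and Pd(P(t-Bu)3)2 in THF/NMP at rt should deliver both methyl groups with no Brønsted base present. The route is rejoined at 11.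

Step 6 (oxidation to the quinone). What may go wrong is incomplete or unselective oxidation: the lipophilic phenol may stay out of the aqueous phase in which the nitroxyl radical decays, and attack at the ortho carbon C2' or over-oxidation may compete. The fallback replaces the stoichiometric radical oxidant by catalytic aerobic oxidation in a homogeneous organic medium. It sets out from 12, which is stirred with Co(salen), the N,N'-bis(salicylidene)ethylenediamine complex of divalent cobalt (10–20 mol %), under O2 (1 atm) in DMF at rt. The cobalt–dioxygen adduct removes the phenolic hydrogen and delivers oxygen to the para carbon C6'. No new compound is made on the way (F0) and the route is rejoined at 14.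

Step 1 (methylation of O7). What may go wrong is loss of site selectivity, with O3'–H methylated in competition with O7–H or both hydroxyls methylated. The fallback reverses the order of protection and methylation, so that only one reactive hydroxyl is present when the diazoalkane is added. It sets out from 1, which 4 (2.2 equiv) and pyridine in CH2Cl2 should acetylate at O7 and O3' to give (2S)-2-(3-acetoxy-4-methoxyphenyl)-5-hydroxy-4-oxochroman-7-yl acetate F2. PhSH (1.1 equiv) with catalytic imidazole in NMP at 0 °C should then remove only the acetate on O7, the ester of the most acidic phenol and so the best acyl donor, giving (2S)-2-(3-acetoxy-4-methoxyphenyl)-5,7-dihydroxychroman-4-one F3. Reagent 2 in MeOH/toluene then methylates O7–H and the route is rejoined at 5, compound 3 being bypassed.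

Further compounds
F1 | step 4 | (2S)-2-(3-acetoxy-4-methoxyphenyl)-5-hydroxy-6,8-diiodo-7-methoxychroman-4-one | COc1ccc(cc1OC(C)=O)[C@@H]2CC(=O)c3c(O)c(I)c(OC)c(I)c3O2
F0 | step 6 | none | none
F2 | step 1 | (2S)-2-(3-acetoxy-4-methoxyphenyl)-5-hydroxy-4-oxochroman-7-yl acetate | COc1ccc(cc1OC(C)=O)[C@@H]2CC(=O)c3c(O)cc(OC(C)=O)cc3O2
F3 | step 1 | (2S)-2-(3-acetoxy-4-methoxyphenyl)-5,7-dihydroxychroman-4-one | COc1ccc(cc1OC(C)=O)[C@@H]2CC(=O)c3c(O)cc(O)cc3O2
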